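At early times the fork already leans one way. Follow a partner molecule in the grey run and the readings put it on left-handed substrate: the loss of that substrate by 4.00 min reads as 0.960 of the partner charged, nearly all, while the right-handed substrate still reads 51%.

| setting | grey | ochre | flask |
|---|---|---|---|
| left-handed substrate | 20 mM | 20 mM | 20 mM |
| right-handed substrate | 20 mM | 20 mM | 20 mM |
| partner | 15 mM (fed, over 20 s) | 22 mM (fed, over 20 s) | 30.0 mM (fed, over 20 s) |
| free catalyst | 14 µM | 14 µM | 14 µM |
| impurity | 1.8 µM | 1.8 µM | 1.8 µM |
| remark | run made earlier | run made earlier |  |
| time |  |  | 4.0 min |

- grey (time / min: right-handed substrate / %, left-handed substrate / %): 0.333: 49, 40; 0.667: 51, 30; 1.00: 51, 23; 2.00: 47, 18; 4.00: 51, 14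
- ochre (time / min: right-handed substrate / %, left-handed substrate / %): 0.833: 52, 19; 1.50: 47, 14; 2.50: 46, 5; 3.00: 49, 6; 4.00: 44, 4

(standard deviation of a reading: 2 percentage points)

- whether the excess of right-handed substrate over left-handed substrate among what is left of the two reaches 90% by 4.0 min (no / yes)
- the highest excess of right-handed substrate over left-handed substrate among what is left of the two up to 4.0 min

- free catalyst is single-handed; left-handed substrate and right-handed substrate are mirror images of each other, charged as a racemate, each of them at the stated concentration
- steps under discussion: free catalyst + right-handed substrate <-> catalyst intermediate B; free catalyst -> spent catalyst B; free catalyst + left-handed substrate <-> catalyst intermediate A; partner + catalyst intermediate A -> free catalyst + left-handed product; partner + catalyst intermediate B -> free catalyst + right-handed product; free catalyst + impurity -> spent catalyst A; left-handed product <-> right-handed product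

So count the partner in equivalents: Φ, partner charged per left-handed substrate charged, is 1.50 for the flask, against 0.750 for grey, where partner is the limiting reagent, and 1.10 for ochre.

The wanted excess needs left-handed substrate L at 0.0526 of right-handed substrate R. With R at the ochre reading 44% of the charge, the partner spent on both substrates, in equivalents, is

Φ* = 2 [1 − R (1 + 0.0526)] = 1.07

Was one number enough? No. The ochre run stands above Φ*, by 0.0263 equivalents reckoned on one scattered reading, yet its readings at 4.00 min give an excess of 83.3%. Φ* tells what the charge can pay for, not how soon. My reckoning is that the flask passes the mark, since its surplus over Φ* of 8.53 mM is far more than ochre's 0.526 mM.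

The forecast says yes, with a top of 96%, holding that “the runs stall mainly because partner runs out”.

The flask gives yes, with a top of 99.4%.

    free catalyst + right-handed substrate ⇌ catalyst intermediate B (K = 530 /M, k = 2.30 × 10⁵ /M/s)
    free catalyst → spent catalyst B (k = 1.30 × 10⁻⁵ /s)
    free catalyst + left-handed substrate ⇌ catalyst intermediate A (K = 410 /M, k = 1.60 × 10⁵ /M/s)
    partner + catalyst intermediate A → free catalyst + left-handed product (k = 6900 /M/s)
    partner + catalyst intermediate B → free catalyst + right-handed product (k = 120 /M/s)
    free catalyst + impurity → spent catalyst A (k = 4.80 × 10⁵ /M/s)
    left-handed product ⇌ right-handed product (k = 0.0110 /s)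

The flask reaches the wanted excess at 1.82 min, with 45.9% right-handed substrate left. That puts the cost at 1.03 equivalents, so the flask's charge stands 9.33 mM above that cost, and the ochre charge stands 1.33 mM above it.

The runs were computed from invented constants, noise included.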